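**Retrosynthetic overview**

- The target comes from acetylation of a hydroxy γ-lactone. That lactone comes from a cis-fused δ-lactone by acyl migration, after the ring-carbinol oxygen is desilylated.
- The δ-lactone and the six-membered carbocycle are closed together by an intramolecular Diels–Alder reaction of a (Z)-2-methylpenta-2,4-dienoate ester onto an (E)-α-methyl enone. The two carbinol stereocentres of the tether set the three ring stereocentres; the ring alkene is then reduced.
- The triene ester comes from esterification of the dienoic acid with an anti-diol mono-silyl ether. That alcohol comes from HWE olefination of a furan-bearing β-ketophosphonate with an anti α-silyloxy-β-hydroxy aldehyde, itself made by a D-proline cross-aldol of silyloxyacetaldehyde with methylglyoxal.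
- Ring order: the furan is bought; the cyclohexene and the six-membered lactone form together (step 8); the five-membered lactone forms last by ring switch (step 10).

Assumption: compounds marked "starting material" (including 7, 10, 11 as 40% aqueous solution) and D-proline are taken as catalogue items; the route is a proposal and has not been run.

**Step 1**
Reactants: 1 furan-3-ylmethanol
Product: 2 3-(bromomethyl)furan
Conditions: PBr3 (0.4 equiv), Et2O, 0 °C, 1 h; used at once as a solution
Reagents that add atoms: phosphorus tribromide, BrP(Br)Br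
Why: PBr3 bromination of a primary furylmethyl alcohol (SN2 on the phosphite ester); no stereocentre is involved.

**Step 2**
Reactants: 3 diethyl (2-oxopropyl)phosphonate; 2 3-(bromomethyl)furan
Product: 5 diethyl [5-(furan-3-yl)-3-oxopentan-2-yl]phosphonate, via γ-alkylated lithium enolate 4 (not isolated)
Conditions: LiN(iPr)2 (2.1 equiv), THF, −78→0 °C; 2, −78→0 °C; then MeI (1.1 equiv), 0 °C→rt
Reagents that add atoms: iodomethane, CI
Why: β-Ketophosphonate dianion alkylation: the dianion reacts first at its more basic terminal carbon with the reactive bromide, and the remaining stabilised enolate is then C-methylated; the new P-bearing centre is racemic and becomes sp2 in step 6.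

**Step 3**
Reactants: 6 acrolein; 7 ethyl 2-[bis(2,2,2-trifluoroethoxy)phosphoryl]propanoate
Product: 8 ethyl (2Z)-2-methylpenta-2,4-dienoate
Conditions: KN(SiMe3)2, 18-crown-6, THF, −78 °C
Reagents that add atoms: none
Why: Still–Gennari variant of the Horner–Wadsworth–Emmons reaction: the electron-poor phosphonate eliminates fast from the kinetic adduct and gives the (Z)-trisubstituted alkene.

**Step 4**
Reactants: 8 ethyl (2Z)-2-methylpenta-2,4-dienoate
Product: 9 (2Z)-2-methylpenta-2,4-dienoic acid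
Conditions: LiOH, THF/H2O 3:1, 0 °C→rt; then cold 1 M HCl to pH 3; stored cold over BHT
Reagents that add atoms: lithium hydroxide, [Li+].[OH-]
Why: Ester saponification under mild conditions that leave the (Z)-alkene geometry unchanged.

**Step 5**
Reactants: 10 [(tert-butyldimethylsilyl)oxy]acetaldehyde; 11 methylglyoxal
Product: 12 (2R,3S)-2-[(tert-butyldimethylsilyl)oxy]-3-hydroxy-4-oxopentanal
Conditions: D-proline (20 mol%), DMF, 4 °C; 11 as its 40% aq. solution in threefold excess; 10 added slowly by syringe pump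
Reagents that add atoms: none
Why: Proline-catalysed enamine cross-aldol addition (Houk–List transition state), in which every atom of both aldehydes is kept: the anti-enamine of 10 adds to the Si face of the aldehyde carbon of 11 under D-proline, giving the anti (2R,3S) adduct, with 11 in excess to suppress self-aldol of 10.

**Step 6**
Reactants: 12 (2R,3S)-2-[(tert-butyldimethylsilyl)oxy]-3-hydroxy-4-oxopentanal; 5 diethyl [5-(furan-3-yl)-3-oxopentan-2-yl]phosphonate
Product: 13 (3S,4S,5E)-4-[(tert-butyldimethylsilyl)oxy]-9-(furan-3-yl)-3-hydroxy-6-methylnon-5-ene-2,7-dione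
Conditions: LiCl, iPr2NEt, MeCN, 0 °C→rt
Reagents that add atoms: none
Why: Masamune–Roush Horner–Wadsworth–Emmons olefination: the mild amine/LiCl conditions spare the β-hydroxy aldehyde, and the α-methyl β-ketophosphonate gives the (E)-trisubstituted enone; both carbinol centres are untouched (the descriptor at the silyloxy carbon changes from R to S only through CIP priorities).

**Step 7**
Reactants: 13 (3S,4S,5E)-4-[(tert-butyldimethylsilyl)oxy]-9-(furan-3-yl)-3-hydroxy-6-methylnon-5-ene-2,7-dione; 9 (2Z)-2-methylpenta-2,4-dienoic acid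
Product: 14 (3S,4S,5E)-4-[(tert-butyldimethylsilyl)oxy]-9-(furan-3-yl)-6-methyl-2,7-dioxonon-5-en-3-yl (2Z)-2-methylpenta-2,4-dienoate
Conditions: DCC, DMAP (10 mol%), CH2Cl2, 0 °C
Reagents that add atoms: none
Why: Steglich esterification of the only free hydroxyl; the neighbouring oxygen is silylated, so no acyl migration can occur, and 0 °C keeps the (Z)-dienoate and the α-ketol centre intact.

**Step 8**
Reactants: 14 (3S,4S,5E)-4-[(tert-butyldimethylsilyl)oxy]-9-(furan-3-yl)-6-methyl-2,7-dioxonon-5-en-3-yl (2Z)-2-methylpenta-2,4-dienoate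
Product: 15 (3S,4S,4aR,5S,8aS)-3-acetyl-4-[(tert-butyldimethylsilyl)oxy]-5-[3-(furan-3-yl)propanoyl]-5,8a-dimethyl-3,4,4a,5,6,8a-hexahydro-1H-isochromen-1-one
Conditions: PhMe (5 mM), BHT (cat.), sealed tube, 170 °C, 36 h
Reagents that add atoms: none
Why: Intramolecular Diels–Alder reaction (ester-tethered deca-1,3,9-triene type): the (Z)-dienoate carries the tether on its inside position so only the cis-fused lactone with the acyl group endo can form, the (E)-enone geometry places the ring methyl cis to the carbinol carbon, and the tether closes through a chair with silyloxy and acetyl equatorial and the allylic C–H eclipsing the enone (1,3-allylic strain with the vinylic methyl), so the diene adds anti to the silyloxy group and sets 4a, 5 and 8a as (4aR,5S,8aS).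

**Step 9**
Reactants: 15 (3S,4S,4aR,5S,8aS)-3-acetyl-4-[(tert-butyldimethylsilyl)oxy]-5-[3-(furan-3-yl)propanoyl]-5,8a-dimethyl-3,4,4a,5,6,8a-hexahydro-1H-isochromen-1-one
Product: 16 (3S,4S,4aR,5S,8aS)-3-acetyl-4-[(tert-butyldimethylsilyl)oxy]-5-[3-(furan-3-yl)propanoyl]-5,8a-dimethyloctahydro-1H-isochromen-1-one
Conditions: 2-nitrobenzenesulfonohydrazide (excess, in portions), Et3N, CH2Cl2, rt
Reagents that add atoms: none
Why: Diimide reduction: syn transfer of H2 to the unconjugated cis-disubstituted ring alkene, leaving furan, ketones, lactone and silyl ether untouched; no stereocentre is formed.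

**Step 10**
Reactants: 16 (3S,4S,4aR,5S,8aS)-3-acetyl-4-[(tert-butyldimethylsilyl)oxy]-5-[3-(furan-3-yl)propanoyl]-5,8a-dimethyloctahydro-1H-isochromen-1-one
Product: 18 (3S,3aR,4S,7aS)-4-[3-(furan-3-yl)propanoyl]-3-[(1S)-1-hydroxy-2-oxopropyl]-4,7a-dimethylhexahydro-2-benzofuran-1(3H)-one, via δ-lactone alcohol 17 (not isolated)
Conditions: HF·pyridine, THF, 0 °C→rt; then camphorsulfonic acid (10 mol%), CH2Cl2, rt
Reagents that add atoms: none
Why: Desilylation followed by acid-catalysed translactonization (intramolecular acyl migration): the freed γ-hydroxyl takes over the acyl group to give the five-membered lactone, expected to be the more stable isomer as in the aldono-1,5- to 1,4-lactone equilibrium, and no stereocentre changes because only acyl C–O bonds are exchanged.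

**Step 11**
Reactants: 18 (3S,3aR,4S,7aS)-4-[3-(furan-3-yl)propanoyl]-3-[(1S)-1-hydroxy-2-oxopropyl]-4,7a-dimethylhexahydro-2-benzofuran-1(3H)-one
Product: 19 (1S)-1-[(3S,3aR,4S,7aS)-4-[3-(furan-3-yl)propanoyl]-4,7a-dimethyl-1-oxooctahydro-2-benzofuran-3-yl]-2-oxopropyl acetate (CNP0170401.2)
Conditions: Ac2O, pyridine, DMAP (cat.), CH2Cl2, 0 °C
Reagents that add atoms: acetic anhydride, CC(=O)OC(C)=O
Why: DMAP-catalysed acetylation of the secondary α-ketol hydroxyl under weakly basic conditions that do not enolise the adjacent ketone, so configuration is retained.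

**Compound list**

1 | furan-3-ylmethanol | OCc1ccoc1 | starting material
2 | 3-(bromomethyl)furan | BrCc1ccoc1 | intermediate
3 | diethyl (2-oxopropyl)phosphonate | CCOP(=O)(OCC)CC(C)=O | starting material
4 | lithium enolate of diethyl [4-(furan-3-yl)-2-oxobutyl]phosphonate (not isolated) | CCOP(=O)(OCC)C=C([O-])CCc1ccoc1.[Li+] | intermediate
5 | diethyl [5-(furan-3-yl)-3-oxopentan-2-yl]phosphonate (racemic) | CCOP(=O)(OCC)C(C)C(=O)CCc1ccoc1 | intermediate
6 | acrolein | C=CC=O | starting material
7 | ethyl 2-[bis(2,2,2-trifluoroethoxy)phosphoryl]propanoate | CCOC(=O)C(C)P(=O)(OCC(F)(F)F)OCC(F)(F)F | starting material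
8 | ethyl (2Z)-2-methylpenta-2,4-dienoate | C=C/C=C(/C)C(=O)OCC | intermediate
9 | (2Z)-2-methylpenta-2,4-dienoic acid | C=C/C=C(/C)C(=O)O | intermediate
10 | [(tert-butyldimethylsilyl)oxy]acetaldehyde | CC(C)(C)[Si](C)(C)OCC=O | starting material
11 | methylglyoxal (2-oxopropanal) | CC(=O)C=O | starting material
12 | (2R,3S)-2-[(tert-butyldimethylsilyl)oxy]-3-hydroxy-4-oxopentanal | CC(=O)[C@@H](O)[C@@H](O[Si](C)(C)C(C)(C)C)C=O | intermediate
13 | (3S,4S,5E)-4-[(tert-butyldimethylsilyl)oxy]-9-(furan-3-yl)-3-hydroxy-6-methylnon-5-ene-2,7-dione | CC(=O)[C@@H](O)[C@@H](O[Si](C)(C)C(C)(C)C)/C=C(\C)C(=O)CCc1ccoc1 | intermediate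
14 | (3S,4S,5E)-4-[(tert-butyldimethylsilyl)oxy]-9-(furan-3-yl)-6-methyl-2,7-dioxonon-5-en-3-yl (2Z)-2-methylpenta-2,4-dienoate | C=C/C=C(/C)C(=O)O[C@H](C(C)=O)[C@@H](O[Si](C)(C)C(C)(C)C)/C=C(\C)C(=O)CCc1ccoc1 | intermediate
15 | (3S,4S,4aR,5S,8aS)-3-acetyl-4-[(tert-butyldimethylsilyl)oxy]-5-[3-(furan-3-yl)propanoyl]-5,8a-dimethyl-3,4,4a,5,6,8a-hexahydro-1H-isochromen-1-one | CC(=O)[C@H]1OC(=O)[C@@]2(C)C=CC[C@](C)(C(=O)CCc3ccoc3)[C@H]2[C@@H]1O[Si](C)(C)C(C)(C)C | intermediate
16 | (3S,4S,4aR,5S,8aS)-3-acetyl-4-[(tert-butyldimethylsilyl)oxy]-5-[3-(furan-3-yl)propanoyl]-5,8a-dimethyloctahydro-1H-isochromen-1-one | CC(=O)[C@H]1OC(=O)[C@@]2(C)CCC[C@](C)(C(=O)CCc3ccoc3)[C@H]2[C@@H]1O[Si](C)(C)C(C)(C)C | intermediate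
17 | (3S,4S,4aR,5S,8aS)-3-acetyl-5-[3-(furan-3-yl)propanoyl]-4-hydroxy-5,8a-dimethyloctahydro-1H-isochromen-1-one (not isolated) | CC(=O)[C@H]1OC(=O)[C@@]2(C)CCC[C@](C)(C(=O)CCc3ccoc3)[C@H]2[C@@H]1O | intermediate
18 | (3S,3aR,4S,7aS)-4-[3-(furan-3-yl)propanoyl]-3-[(1S)-1-hydroxy-2-oxopropyl]-4,7a-dimethylhexahydro-2-benzofuran-1(3H)-one | CC(=O)[C@@H](O)[C@H]1OC(=O)[C@@]2(C)CCC[C@](C)(C(=O)CCc3ccoc3)[C@@H]12 | intermediate
19 | (1S)-1-[(3S,3aR,4S,7aS)-4-[3-(furan-3-yl)propanoyl]-4,7a-dimethyl-1-oxooctahydro-2-benzofuran-3-yl]-2-oxopropyl acetate | CC(=O)O[C@H](C(C)=O)[C@H]1OC(=O)[C@@]2(C)CCC[C@](C)(C(=O)CCc3ccoc3)[C@@H]12 | target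

**Step count**

Total: 11 steps. Longest linear sequence: 8 steps (steps 1, 2, 6, 7, 8, 9, 10, 11).

**Steps most likely to fail, with fallbacks**

Step 8 (cycloaddition). The tether forces the enone β-carbon to bond to the ester-bearing, doubly substituted diene terminus, against the polarisation of a dienoate, and two quaternary carbons are made. The fallback sets out from 7 and 13 and comes back at 16. Instead of forcing 14, the diene is re-polarised with a removable donor. Thiophenol and 3-(dimethylamino)acrolein (acid-catalysed addition–elimination) give (2E)-3-(phenylsulfanyl)prop-2-enal F1. Still–Gennari olefination of F1 with 7 gives ethyl (2Z,4E)-2-methyl-5-(phenylsulfanyl)penta-2,4-dienoate F2. LiOH hydrolysis gives (2Z,4E)-2-methyl-5-(phenylsulfanyl)penta-2,4-dienoic acid F3. DCC/DMAP coupling with 13 gives the sulfanyl triene ester F4. In this push–pull diene the ester-bearing terminus is the nucleophilic one, matched to the enone β-carbon, so the same tethered cycloaddition should run at lower temperature to the 6-(phenylsulfanyl) cycloadduct F5 (sulfur cis to the acyl group, since the outside diene substituent and the endo acyl group end up on the same face). Bu3SnH/AIBN cleaves the allylic C–S bond to give 15 together with its double-bond isomer F6, and both are saturated under the conditions of step 9 to 16.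

Step 5 (cross-aldol). Methylglyoxal is an aqueous hydrate and can also act as an enamine donor through its ketone, which may erode yield and selectivity. The fallback sets out from 10 and comes back at 14. The non-enolisable 3-(trimethylsilyl)prop-2-ynal is used as acceptor and the methyl ketone is unmasked later. D-Proline cross-aldol gives (2R,3R)-2-[(tert-butyldimethylsilyl)oxy]-3-hydroxy-5-(trimethylsilyl)pent-4-ynal F7, with the same spatial arrangement as 12. Olefination with 5 as in step 6 gives the enynone alcohol F8. Esterification with 9 as in step 7 gives the propargylic dienoate F9. Ph3PAuCl/AgSbF6 in wet dioxane then hydrates the alkyne with loss of the silyl group, the neighbouring ester carbonyl directing water to the inner carbon, to give 14.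

Step 10 (lactone ring switch). The six- to five-membered lactone isomerisation is an equilibrium whose position is not known for this congested system. The fallback sets out from 16 and comes back at 19. The order of events is made kinetic. AlMe3/MeNH(OMe)·HCl opens the δ-lactone of 16 to the hydroxy Weinreb amide F10. Ac2O/pyridine/DMAP acetylates the freed side-chain hydroxyl to give the acetoxy Weinreb amide F11. HF·pyridine then removes the silyl group, and the freed hydroxyl can only close the five-membered lactone onto the amide (camphorsulfonic acid), giving 19 directly.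

**Further compounds**

F1 | step 8 | (2E)-3-(phenylsulfanyl)prop-2-enal | O=C/C=C/Sc1ccccc1
F2 | step 8 | ethyl (2Z,4E)-2-methyl-5-(phenylsulfanyl)penta-2,4-dienoate | CCOC(=O)/C(C)=C\C=C\Sc1ccccc1
F3 | step 8 | (2Z,4E)-2-methyl-5-(phenylsulfanyl)penta-2,4-dienoic acid | OC(=O)/C(C)=C\C=C\Sc1ccccc1
F4 | step 8 | (3S,4S,5E)-4-[(tert-butyldimethylsilyl)oxy]-9-(furan-3-yl)-6-methyl-2,7-dioxonon-5-en-3-yl (2Z,4E)-2-methyl-5-(phenylsulfanyl)penta-2,4-dienoate | CC(=O)[C@@H](OC(=O)/C(C)=C\C=C\Sc1ccccc1)[C@@H](O[Si](C)(C)C(C)(C)C)/C=C(\C)C(=O)CCc1ccoc1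
F5 | step 8 | (3S,4S,4aS,5S,6S,8aS)-3-acetyl-4-[(tert-butyldimethylsilyl)oxy]-5-[3-(furan-3-yl)propanoyl]-5,8a-dimethyl-6-(phenylsulfanyl)-3,4,4a,5,6,8a-hexahydro-1H-isochromen-1-one | CC(=O)[C@H]1OC(=O)[C@@]2(C)C=C[C@H](Sc3ccccc3)[C@](C)(C(=O)CCc3ccoc3)[C@H]2[C@@H]1O[Si](C)(C)C(C)(C)C
F6 | step 8 | (3S,4S,4aR,5S,8aS)-3-acetyl-4-[(tert-butyldimethylsilyl)oxy]-5-[3-(furan-3-yl)propanoyl]-5,8a-dimethyl-3,4,4a,5,8,8a-hexahydro-1H-isochromen-1-one | CC(=O)[C@H]1OC(=O)[C@@]2(C)CC=C[C@](C)(C(=O)CCc3ccoc3)[C@H]2[C@@H]1O[Si](C)(C)C(C)(C)C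
F7 | step 5 | (2R,3R)-2-[(tert-butyldimethylsilyl)oxy]-3-hydroxy-5-(trimethylsilyl)pent-4-ynal | C[Si](C)(C)C#C[C@@H](O)[C@@H](O[Si](C)(C)C(C)(C)C)C=O
F8 | step 5 | (4E,6S,7R)-6-[(tert-butyldimethylsilyl)oxy]-1-(furan-3-yl)-7-hydroxy-4-methyl-9-(trimethylsilyl)non-4-en-8-yn-3-one | C[Si](C)(C)C#C[C@@H](O)[C@@H](O[Si](C)(C)C(C)(C)C)/C=C(\C)C(=O)CCc1ccoc1
F9 | step 5 | (3R,4S,5E)-4-[(tert-butyldimethylsilyl)oxy]-9-(furan-3-yl)-6-methyl-7-oxo-1-(trimethylsilyl)non-5-en-1-yn-3-yl (2Z)-2-methylpenta-2,4-dienoate | C=C/C=C(/C)C(=O)O[C@H](C#C[Si](C)(C)C)[C@@H](O[Si](C)(C)C(C)(C)C)/C=C(\C)C(=O)CCc1ccoc1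
F10 | step 10 | (1S,2R,3S)-2-[(1S,2S)-1-[(tert-butyldimethylsilyl)oxy]-2-hydroxy-3-oxobutyl]-3-[3-(furan-3-yl)propanoyl]-N-methoxy-N,1,3-trimethylcyclohexane-1-carboxamide | CC(=O)[C@@H](O)[C@@H](O[Si](C)(C)C(C)(C)C)[C@H]1[C@@](C)(C(=O)N(C)OC)CCC[C@]1(C)C(=O)CCc1ccoc1
F11 | step 10 | (1S,2S)-1-[(tert-butyldimethylsilyl)oxy]-1-[(1R,2S,6S)-2-[3-(furan-3-yl)propanoyl]-6-[methoxy(methyl)carbamoyl]-2,6-dimethylcyclohexyl]-3-oxobutan-2-yl acetate | CC(=O)[C@@H](OC(C)=O)[C@@H](O[Si](C)(C)C(C)(C)C)[C@H]1[C@@](C)(C(=O)N(C)OC)CCC[C@]1(C)C(=O)CCc1ccoc1
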